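**Strategy.** The plan cuts ring C of the flavanone at O1–C8a and C4–C4a. Ring A is a 5,7-dioxygenated arene joined to ring C only through these two ortho bonds, so it can arrive last as 3,5-bis(benzyloxy)benzyne. In one operation the aryne is inserted between the hydroxyl oxygen and the ester carbonyl of an anti aldol adduct, closing the chromanone without touching C2 or C3. The precursor is the (2R,3S) methyl 3-hydroxy-2,3-diarylpropanoate whose C2 aryl group is the benzyl-protected 7-O-methylapigenin unit and whose C3 aryl group is 4-benzyloxyphenyl. Its two stereocentres come from an auxiliary-controlled anti aldol. Global hydrogenolysis ends the route.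

Key step: step 11

Assumption: the target is read as the trans (2S,3R) flavanone; 2',6'-dihydroxy-4'-methoxyacetophenone, 4-(benzyloxy)-3-bromobenzaldehyde, 3,5-bis(benzyloxy)phenol, (R)-4-benzyl-1,3-thiazolidine-2-thione and (2-tert-butoxy-2-oxoethyl)zinc bromide in THF are taken as purchased.

**Route**

Step 1
Reactants: 1 2',6'-dihydroxy-4'-methoxyacetophenone
Product: 2 1-[2-(benzyloxy)-6-hydroxy-4-methoxyphenyl]ethan-1-one
Conditions: BnBr (1.05 equiv), K2CO3, acetone, reflux
Reagents that add atoms: benzyl bromide, BrCc1ccccc1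
Why: Williamson ether synthesis on a symmetric bis-phenol, in which the hydroxyl that remains after the first benzylation is held by a hydrogen bond to the ketone and is much less nucleophilic, so one equivalent of benzyl bromide should stop at the mono-ether.

Step 2
Reactants: 2 1-[2-(benzyloxy)-6-hydroxy-4-methoxyphenyl]ethan-1-one; 3 4-(benzyloxy)-3-bromobenzaldehyde
Product: 4 (E)-1-[2-(benzyloxy)-6-hydroxy-4-methoxyphenyl]-3-[4-(benzyloxy)-3-bromophenyl]prop-2-en-1-one
Conditions: KOH (aq.), EtOH, rt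
Reagents that add atoms: none
Why: Claisen–Schmidt condensation, in which the methyl ketone enolate adds to the non-enolisable aldehyde and the aldol dehydrates by E1cB to the conjugated E-enone, while the aryl bromide and the benzyl ethers are inert to hydroxide at room temperature.

Step 3
Reactants: 4 (E)-1-[2-(benzyloxy)-6-hydroxy-4-methoxyphenyl]-3-[4-(benzyloxy)-3-bromophenyl]prop-2-en-1-one
Product: 5 5-(benzyloxy)-2-[4-(benzyloxy)-3-bromophenyl]-7-methoxy-4H-chromen-4-one
Conditions: I2 (0.1 equiv), DMSO, 130 °C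
Reagents that add atoms: none
Why: Iodine-catalysed oxidative cyclisation of a 2'-hydroxychalcone (oxa-Michael closure, α-iodination, loss of HI, iodide reoxidised by DMSO), the standard entry to flavones, which aryl bromides and benzyl ethers tolerate.

Step 4
Reactants: 5 5-(benzyloxy)-2-[4-(benzyloxy)-3-bromophenyl]-7-methoxy-4H-chromen-4-one; 6 (2-tert-butoxy-2-oxoethyl)zinc bromide
Product: 7 tert-butyl 2-{2-(benzyloxy)-5-[5-(benzyloxy)-7-methoxy-4-oxo-4H-chromen-2-yl]phenyl}acetate
Conditions: Pd2(dba)3 (cat.), XPhos, THF, 60 °C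
Reagents that add atoms: none
Why: Palladium-catalysed α-arylation of a zinc ester enolate (Negishi-type coupling of a Reformatsky reagent) through oxidative addition of the aryl bromide to zerovalent palladium, transmetalation from zinc and C–C reductive elimination, with a nucleophile mild enough to leave the γ-pyrone untouched.

Step 5
Reactants: 7 tert-butyl 2-{2-(benzyloxy)-5-[5-(benzyloxy)-7-methoxy-4-oxo-4H-chromen-2-yl]phenyl}acetate
Product: 8 2-{2-(benzyloxy)-5-[5-(benzyloxy)-7-methoxy-4-oxo-4H-chromen-2-yl]phenyl}acetic acid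
Conditions: TFA, CH2Cl2, rt
Reagents that add atoms: none
Why: Acidolysis of the tert-butyl ester by loss of the tert-butyl cation as 2-methylpropene, under which aryl benzyl ethers and the chromone should survive for the short time needed at room temperature.

Step 6
Reactants: 8 2-{2-(benzyloxy)-5-[5-(benzyloxy)-7-methoxy-4-oxo-4H-chromen-2-yl]phenyl}acetic acid; 9 (R)-4-benzyl-1,3-thiazolidine-2-thione
Product: 10 1-[(4R)-4-benzyl-2-thioxo-1,3-thiazolidin-3-yl]-2-{2-(benzyloxy)-5-[5-(benzyloxy)-7-methoxy-4-oxo-4H-chromen-2-yl]phenyl}ethan-1-one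
Conditions: EDC·HCl, DMAP (cat.), CH2Cl2, 0 °C to rt
Reagents that add atoms: none
Why: Carbodiimide coupling with DMAP catalysis (Steglich-type acylation) joins the acid to the ring nitrogen of the thiazolidinethione under near-neutral conditions.

Step 7
Reactants: 10 1-[(4R)-4-benzyl-2-thioxo-1,3-thiazolidin-3-yl]-2-{2-(benzyloxy)-5-[5-(benzyloxy)-7-methoxy-4-oxo-4H-chromen-2-yl]phenyl}ethan-1-one; 11 4-(benzyloxy)benzaldehyde
Product: 13 (2R,3S)-3-[4-(benzyloxy)phenyl]-2-{2-(benzyloxy)-5-[5-(benzyloxy)-7-methoxy-4-oxo-4H-chromen-2-yl]phenyl}-1-[(4R)-4-benzyl-2-thioxo-1,3-thiazolidin-3-yl]-3-hydroxypropan-1-one, via trimethylsilyl ether of the anti aldol imide 12 (not isolated)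
Conditions: MgBr2·OEt2 (0.2 equiv), Et3N, TMSCl, EtOAc, rt; then 1 M HCl, THF, rt
Reagents that add atoms: chlorotrimethylsilane, C[Si](C)(C)Cl (its silyl group is carried by 12 and is gone in 13)
Why: Magnesium halide-catalysed direct anti aldol of an N-acylthiazolidinethione, in which soft enolisation gives the Z-enolate, silylation of the aldolate turns the magnesium over, the anti-selective transition state places the C2 aryl group and the C3 oxygen anti, and the (4R)-benzyl group of the auxiliary leaves one enolate face open, which should set C2 as R and C3 as S.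

Step 8
Reactants: 13 (2R,3S)-3-[4-(benzyloxy)phenyl]-2-{2-(benzyloxy)-5-[5-(benzyloxy)-7-methoxy-4-oxo-4H-chromen-2-yl]phenyl}-1-[(4R)-4-benzyl-2-thioxo-1,3-thiazolidin-3-yl]-3-hydroxypropan-1-one
Product: 14 methyl (2R,3S)-2-{2-(benzyloxy)-5-[5-(benzyloxy)-7-methoxy-4-oxo-4H-chromen-2-yl]phenyl}-3-[4-(benzyloxy)phenyl]-3-hydroxypropanoate (anti)
Conditions: MeOH, imidazole, CH2Cl2, rt
Reagents that add atoms: methanol, CO
Why: Nucleophilic acyl substitution on the activated N-acylthiazolidinethione by methanol with imidazole as acyl-transfer catalyst needs no strong base, so neither retro-aldol cleavage nor epimerisation at the benzylic C2 is expected, and the auxiliary is returned.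

Step 9
Reactants: 15 3,5-bis(benzyloxy)phenol
Product: 16 3,5-bis(benzyloxy)-2-bromophenol
Conditions: NBS (1.0 equiv), i-Pr2NH (cat.), CH2Cl2, 0 °C
Reagents that add atoms: N-bromosuccinimide, O=C1CCC(=O)N1Br
Why: Electrophilic aromatic bromination with ortho delivery from the N-bromoamine hydrogen-bonded to the phenol, so that C2 (ortho to the hydroxyl, para to a benzyloxy group) is attacked while C4 is shielded by two flanking benzyloxy groups.

Step 10
Reactants: 16 3,5-bis(benzyloxy)-2-bromophenol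
Product: 19 3,5-bis(benzyloxy)-2-(trimethylsilyl)phenyl trifluoromethanesulfonate, via aryl trimethylsilyl ether 17 (not isolated), via lithium 2-(trimethylsilyl)phenoxide 18 (not isolated)
Conditions: HMDS, THF, 65 °C, evaporate; n-BuLi, THF, −78 °C; Tf2O, −78 °C to rt
Reagents that add atoms: hexamethyldisilazane, C[Si](C)(C)N[Si](C)(C)C; trifluoromethanesulfonic anhydride, O=S(=O)(OS(=O)(=O)C(F)(F)F)C(F)(F)F
Why: Standard route to ortho-silylaryl triflates by O-silylation, bromine–lithium exchange, anionic 1,3 O-to-C silyl migration (retro-Brook rearrangement) and O-triflation of the lithium phenoxide, the exchange at −78 °C being much faster than lithiation at a benzylic ether position.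

Step 11
Reactants: 14 methyl (2R,3S)-2-{2-(benzyloxy)-5-[5-(benzyloxy)-7-methoxy-4-oxo-4H-chromen-2-yl]phenyl}-3-[4-(benzyloxy)phenyl]-3-hydroxypropanoate; 19 3,5-bis(benzyloxy)-2-(trimethylsilyl)phenyl trifluoromethanesulfonate
Product: 22 (2S,3R)-5,7-bis(benzyloxy)-3-{2-(benzyloxy)-5-[5-(benzyloxy)-7-methoxy-4-oxo-4H-chromen-2-yl]phenyl}-2-[4-(benzyloxy)phenyl]chroman-4-one (trans), via 3,5-bis(benzyloxy)benzyne 20 (not isolated), via caesium aryl anion adduct 21 (not isolated)
Conditions: CsF (4 equiv), 19 (1.5 equiv, in portions), 4 Å molecular sieves, THF, 65 °C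
Reagents that add atoms: none
Why: Proposed new method: fluoride attacks silicon in 19 and triflate departs to give aryne 20; the fluoride-hydrogen-bonded hydroxyl oxygen of 14 adds to the aryne carbon remote from the adjacent benzyloxy group, the charge of the resulting aryl anion 21 sits on the carbon next to that group where the C–O bond stabilises it inductively, and this anion attacks the ester carbonyl with loss of methoxide, so that O1–C8a and C4–C4a form in one flask. The closest known reaction types are the CsF-mediated annulation of salicylate esters with arynes to xanthones, aryne insertion into aliphatic O–H bonds, and the aryne insertion of carboxylic acids that leads to ortho-hydroxyaryl ketones and chromanones; an aliphatic β-hydroxy ester has not been used as the two-point partner. Ring C closes by 6-exo-trig acyl substitution. No stereocentre is made: C2 and C3 are those of the aldol, the C2–O bond is never broken, and the trans 2,3-diequatorial arrangement is also the thermodynamic one should C3 enolise. The step needs oxygen attack at the right aryne carbon, which the 3-benzyloxy substituent dictates (it places the ether groups at C5 and C7), and acylation faster than protonation of 21, which aprotic THF with sparingly soluble CsF and bifluoride favours. It also needs the absence of retro-aldol cleavage and of base-induced opening of ring C, for which the low standing concentration of fluoride, the moderate temperature and an excess of 19 that consumes the released methoxide are relied on.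

Step 12
Reactants: 22 (2S,3R)-5,7-bis(benzyloxy)-3-{2-(benzyloxy)-5-[5-(benzyloxy)-7-methoxy-4-oxo-4H-chromen-2-yl]phenyl}-2-[4-(benzyloxy)phenyl]chroman-4-one
Product: 23 2-{3-[(2S,3R)-5,7-dihydroxy-2-(4-hydroxyphenyl)-4-oxochroman-3-yl]-4-hydroxyphenyl}-5-hydroxy-7-methoxy-4H-chromen-4-one
Conditions: H2 (1 atm), 10% Pd/C, EtOAc/MeOH, rt
Reagents that add atoms: none
Why: Heterogeneous hydrogenolysis of the five aryl benzyl ethers, under which the chromone C2=C3 bond, the aryl ketone and the benzylic C2–O1 bond of the flavanone are reduced much more slowly at one atmosphere and no stereocentre is touched, so stopping after uptake of five equivalents should give the target.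

**Compound list**

1 | 2',6'-dihydroxy-4'-methoxyacetophenone | CC(=O)c1c(O)cc(OC)cc1O | starting material
2 | 1-[2-(benzyloxy)-6-hydroxy-4-methoxyphenyl]ethan-1-one | CC(=O)c1c(O)cc(OC)cc1OCc1ccccc1 | intermediate
3 | 4-(benzyloxy)-3-bromobenzaldehyde | O=Cc1ccc(OCc2ccccc2)c(Br)c1 | starting material
4 | (E)-1-[2-(benzyloxy)-6-hydroxy-4-methoxyphenyl]-3-[4-(benzyloxy)-3-bromophenyl]prop-2-en-1-one | COc1cc(O)c(C(=O)/C=C/c2ccc(OCc3ccccc3)c(Br)c2)c(OCc2ccccc2)c1 | intermediate
5 | 5-(benzyloxy)-2-[4-(benzyloxy)-3-bromophenyl]-7-methoxy-4H-chromen-4-one | COc1cc(OCc2ccccc2)c2c(=O)cc(-c3ccc(OCc4ccccc4)c(Br)c3)oc2c1 | intermediate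
6 | (2-tert-butoxy-2-oxoethyl)zinc bromide | CC(C)(C)OC(=O)C[Zn]Br | starting material
7 | tert-butyl 2-{2-(benzyloxy)-5-[5-(benzyloxy)-7-methoxy-4-oxo-4H-chromen-2-yl]phenyl}acetate | COc1cc(OCc2ccccc2)c2c(=O)cc(-c3ccc(OCc4ccccc4)c(CC(=O)OC(C)(C)C)c3)oc2c1 | intermediate
8 | 2-{2-(benzyloxy)-5-[5-(benzyloxy)-7-methoxy-4-oxo-4H-chromen-2-yl]phenyl}acetic acid | COc1cc(OCc2ccccc2)c2c(=O)cc(-c3ccc(OCc4ccccc4)c(CC(=O)O)c3)oc2c1 | intermediate
9 | (R)-4-benzyl-1,3-thiazolidine-2-thione | S=C1N[C@H](Cc2ccccc2)CS1 | starting material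
10 | 1-[(4R)-4-benzyl-2-thioxo-1,3-thiazolidin-3-yl]-2-{2-(benzyloxy)-5-[5-(benzyloxy)-7-methoxy-4-oxo-4H-chromen-2-yl]phenyl}ethan-1-one | COc1cc(OCc2ccccc2)c2c(=O)cc(-c3ccc(OCc4ccccc4)c(CC(=O)N4[C@H](Cc5ccccc5)CSC4=S)c3)oc2c1 | intermediate
11 | 4-(benzyloxy)benzaldehyde | O=Cc1ccc(OCc2ccccc2)cc1 | starting material
12 | trimethylsilyl ether of the (2R,3S) anti aldol imide 13 | COc1cc(OCc2ccccc2)c2c(=O)cc(-c3ccc(OCc4ccccc4)c([C@@H](C(=O)N4[C@H](Cc5ccccc5)CSC4=S)[C@H](O[Si](C)(C)C)c4ccc(OCc5ccccc5)cc4)c3)oc2c1 | intermediate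
13 | (2R,3S)-3-[4-(benzyloxy)phenyl]-2-{2-(benzyloxy)-5-[5-(benzyloxy)-7-methoxy-4-oxo-4H-chromen-2-yl]phenyl}-1-[(4R)-4-benzyl-2-thioxo-1,3-thiazolidin-3-yl]-3-hydroxypropan-1-one | COc1cc(OCc2ccccc2)c2c(=O)cc(-c3ccc(OCc4ccccc4)c([C@@H](C(=O)N4[C@H](Cc5ccccc5)CSC4=S)[C@H](O)c4ccc(OCc5ccccc5)cc4)c3)oc2c1 | intermediate
14 | methyl (2R,3S)-2-{2-(benzyloxy)-5-[5-(benzyloxy)-7-methoxy-4-oxo-4H-chromen-2-yl]phenyl}-3-[4-(benzyloxy)phenyl]-3-hydroxypropanoate | COc1cc(OCc2ccccc2)c2c(=O)cc(-c3ccc(OCc4ccccc4)c([C@@H](C(=O)OC)[C@H](O)c4ccc(OCc5ccccc5)cc4)c3)oc2c1 | intermediate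
15 | 3,5-bis(benzyloxy)phenol | Oc1cc(OCc2ccccc2)cc(OCc2ccccc2)c1 | starting material
16 | 3,5-bis(benzyloxy)-2-bromophenol | Oc1cc(OCc2ccccc2)cc(OCc2ccccc2)c1Br | intermediate
17 | [3,5-bis(benzyloxy)-2-bromophenoxy]trimethylsilane | C[Si](C)(C)Oc1cc(OCc2ccccc2)cc(OCc2ccccc2)c1Br | intermediate
18 | lithium 3,5-bis(benzyloxy)-2-(trimethylsilyl)phenoxide | [Li+].[O-]c1cc(OCc2ccccc2)cc(OCc2ccccc2)c1[Si](C)(C)C | intermediate
19 | 3,5-bis(benzyloxy)-2-(trimethylsilyl)phenyl trifluoromethanesulfonate | C[Si](C)(C)c1c(OCc2ccccc2)cc(OCc2ccccc2)cc1OS(=O)(=O)C(F)(F)F | intermediate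
20 | 3,5-bis(benzyloxy)benzyne | C1#CC(OCc2ccccc2)=CC(OCc2ccccc2)=C1 | intermediate
21 | caesium aryl anion from O-addition of 14 to 20 (charge on the carbon between the two ether oxygens) | COc1cc(OCc2ccccc2)c2c(=O)cc(-c3ccc(OCc4ccccc4)c([C@@H](C(=O)OC)[C@H](Oc4cc(OCc5ccccc5)cc(OCc5ccccc5)[c-]4)c4ccc(OCc5ccccc5)cc4)c3)oc2c1.[Cs+] | intermediate
22 | (2S,3R)-5,7-bis(benzyloxy)-3-{2-(benzyloxy)-5-[5-(benzyloxy)-7-methoxy-4-oxo-4H-chromen-2-yl]phenyl}-2-[4-(benzyloxy)phenyl]chroman-4-one | COc1cc(OCc2ccccc2)c2c(=O)cc(-c3ccc(OCc4ccccc4)c([C@H]4C(=O)c5c(OCc6ccccc6)cc(OCc6ccccc6)cc5O[C@@H]4c4ccc(OCc5ccccc5)cc4)c3)oc2c1 | intermediate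
23 | 2-{3-[(2S,3R)-5,7-dihydroxy-2-(4-hydroxyphenyl)-4-oxochroman-3-yl]-4-hydroxyphenyl}-5-hydroxy-7-methoxy-4H-chromen-4-one | COc1cc(O)c2c(=O)cc(-c3ccc(O)c([C@H]4C(=O)c5c(O)cc(O)cc5O[C@@H]4c4ccc(O)cc4)c3)oc2c1 | target

**Step count and risks**

Total step count: 12. Longest linear sequence: 10 steps (steps 1 to 8, then 11 and 12); the aryne precursor arm is 2 steps (9 and 10).

Steps most likely to fail:

1. Step 11. The aryl anion may be protonated before it acylates, so that only O-arylation occurs. The hydroxy ester may also fragment by retro-aldol cleavage, or ring C may reopen through the C3 enolate with loss of configuration. Fallback: setting out from 14 and 19, the two bonds would be made one after the other by known reactions. Aryne insertion into the O–H bond under proton-transfer conditions (KF, 18-crown-6, THF, −20 °C) should give methyl (2R,3S)-3-[3,5-bis(benzyloxy)phenoxy]-2-{2-(benzyloxy)-5-[5-(benzyloxy)-7-methoxy-4-oxo-4H-chromen-2-yl]phenyl}-3-[4-(benzyloxy)phenyl]propanoate F1. Hydrolysis with Me3SnOH in 1,2-dichloroethane at 70 °C, chosen to avoid a basic medium that could eliminate the aryloxide, would give (2R,3S)-3-[3,5-bis(benzyloxy)phenoxy]-2-{2-(benzyloxy)-5-[5-(benzyloxy)-7-methoxy-4-oxo-4H-chromen-2-yl]phenyl}-3-[4-(benzyloxy)phenyl]propanoic acid F2. Trifluoroacetic anhydride in CH2Cl2 at 0 °C would then close ring C by intramolecular Friedel–Crafts acylation ortho to the ether oxygen of the electron-rich ring, coming back to the route at 22.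

2. Step 7. Anti/syn or facial selectivity may be poor for an arylacetyl imide, and turnover may be slow if magnesium is held by the chromone carbonyl or if the electron-rich aldehyde reacts sluggishly. Fallback: setting out from 10, only the carbinol centre would be set by the aldol and C3 would be left to thermodynamic control. The chelated titanium enolate (TiCl4 1 equiv, i-Pr2NEt 1 equiv, CH2Cl2, −78 °C) and 11 should give the syn adduct (2S,3S)-3-[4-(benzyloxy)phenyl]-2-{2-(benzyloxy)-5-[5-(benzyloxy)-7-methoxy-4-oxo-4H-chromen-2-yl]phenyl}-1-[(4R)-4-benzyl-2-thioxo-1,3-thiazolidin-3-yl]-3-hydroxypropan-1-one F3. Methanolysis as in step 8 would give methyl (2S,3S)-2-{2-(benzyloxy)-5-[5-(benzyloxy)-7-methoxy-4-oxo-4H-chromen-2-yl]phenyl}-3-[4-(benzyloxy)phenyl]-3-hydroxypropanoate F4. Annulation with 19 as in step 11 would give cis-(2S,3S)-5,7-bis(benzyloxy)-3-{2-(benzyloxy)-5-[5-(benzyloxy)-7-methoxy-4-oxo-4H-chromen-2-yl]phenyl}-2-[4-(benzyloxy)phenyl]chroman-4-one F5. Catalytic DBU in CH2Cl2 would then epimerise C3 to the trans isomer, coming back to the route at 22.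

3. Step 4. Oxidative addition and transmetalation may be slow at the bromide flanked by a benzyloxy group, with protodebromination or attack of the zinc enolate on the pyranone competing. Fallback: setting out from 5, a stabilised enolate would be arylated and one carboxyl group removed afterwards. Coupling with di-tert-butyl malonate (Pd(dba)2, P(t-Bu)3, K3PO4, toluene, 70 °C) should give di-tert-butyl 2-{2-(benzyloxy)-5-[5-(benzyloxy)-7-methoxy-4-oxo-4H-chromen-2-yl]phenyl}malonate F6. TFA in CH2Cl2 followed by warming in toluene would cleave both esters and decarboxylate the malonic acid, coming back to the route at 8.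

**Further compounds**

F1 | step 11 | methyl (2R,3S)-3-[3,5-bis(benzyloxy)phenoxy]-2-{2-(benzyloxy)-5-[5-(benzyloxy)-7-methoxy-4-oxo-4H-chromen-2-yl]phenyl}-3-[4-(benzyloxy)phenyl]propanoate | COc1cc(OCc2ccccc2)c2c(=O)cc(-c3ccc(OCc4ccccc4)c([C@@H](C(=O)OC)[C@H](Oc4cc(OCc5ccccc5)cc(OCc5ccccc5)c4)c4ccc(OCc5ccccc5)cc4)c3)oc2c1
F2 | step 11 | (2R,3S)-3-[3,5-bis(benzyloxy)phenoxy]-2-{2-(benzyloxy)-5-[5-(benzyloxy)-7-methoxy-4-oxo-4H-chromen-2-yl]phenyl}-3-[4-(benzyloxy)phenyl]propanoic acid | COc1cc(OCc2ccccc2)c2c(=O)cc(-c3ccc(OCc4ccccc4)c([C@@H](C(=O)O)[C@H](Oc4cc(OCc5ccccc5)cc(OCc5ccccc5)c4)c4ccc(OCc5ccccc5)cc4)c3)oc2c1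
F3 | step 7 | (2S,3S)-3-[4-(benzyloxy)phenyl]-2-{2-(benzyloxy)-5-[5-(benzyloxy)-7-methoxy-4-oxo-4H-chromen-2-yl]phenyl}-1-[(4R)-4-benzyl-2-thioxo-1,3-thiazolidin-3-yl]-3-hydroxypropan-1-one | COc1cc(OCc2ccccc2)c2c(=O)cc(-c3ccc(OCc4ccccc4)c([C@H](C(=O)N4[C@H](Cc5ccccc5)CSC4=S)[C@H](O)c4ccc(OCc5ccccc5)cc4)c3)oc2c1
F4 | step 7 | methyl (2S,3S)-2-{2-(benzyloxy)-5-[5-(benzyloxy)-7-methoxy-4-oxo-4H-chromen-2-yl]phenyl}-3-[4-(benzyloxy)phenyl]-3-hydroxypropanoate | COc1cc(OCc2ccccc2)c2c(=O)cc(-c3ccc(OCc4ccccc4)c([C@H](C(=O)OC)[C@H](O)c4ccc(OCc5ccccc5)cc4)c3)oc2c1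
F5 | step 7 | cis-(2S,3S)-5,7-bis(benzyloxy)-3-{2-(benzyloxy)-5-[5-(benzyloxy)-7-methoxy-4-oxo-4H-chromen-2-yl]phenyl}-2-[4-(benzyloxy)phenyl]chroman-4-one | COc1cc(OCc2ccccc2)c2c(=O)cc(-c3ccc(OCc4ccccc4)c([C@@H]4C(=O)c5c(OCc6ccccc6)cc(OCc6ccccc6)cc5O[C@@H]4c4ccc(OCc5ccccc5)cc4)c3)oc2c1
F6 | step 4 | di-tert-butyl 2-{2-(benzyloxy)-5-[5-(benzyloxy)-7-methoxy-4-oxo-4H-chromen-2-yl]phenyl}malonate | COc1cc(OCc2ccccc2)c2c(=O)cc(-c3ccc(OCc4ccccc4)c(C(C(=O)OC(C)(C)C)C(=O)OC(C)(C)C)c3)oc2c1
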